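If part of the catalyst sits in L.X, the rate of J follows free [L], not the L charged, so I began there.

the same everywhere: D 20.0 mM; L 20 µM; X 35 µM

| run | J | E | time | remark |
|---|---|---|---|---|
| west | 20 mM | 60.0 mM | 50 s | a closed flask charged with all of it at once and left for 50 s |
| south-east | 20 mM (fed, over 50.0 s) | 60.0 mM | 50 s | a stirred flask in which J is dosed at a steady rate over 50.0 s without added volume, worked up at 50 s |
| east | 20 mM | 60.0 mM (fed, over 50.0 s) | 50 s | all but E at the start; E goes in evenly over 50.0 s, the run ends at 50 s |
| south | 20 mM | 60.0 mM |  | one stirred flow tank at steady state, fed with the mixture as stated, mean residence time 50 s |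

    J + E + L → L + G (k1 = 25200 M⁻² s⁻¹)
    D + E + L → L + Z (k2 = 1510 M⁻² s⁻¹)
    L + X ⇌ L.X (K3 = 10100 M⁻¹, k3 = 700 M⁻¹ s⁻¹)

- the stated concentrations are those of everything mixed, before any reaction; amounts are the same in each set-up
- the feed brings no volume worth counting
- run time (west): 50 s

1. the set-up with the highest amount of G at the outlet or at the end, in percent of the J put in ("none" if the first two lie within 2 percentage points) (west / south-east / east / south / none)
2. amount of G at the outlet or at the end, in percent of the J put in, west
3. amount of G at the outlet or at the end, in percent of the J put in, south-east
4. amount of G at the outlet or at the end, in percent of the J put in, east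
5. amount of G at the outlet or at the end, in percent of the J put in, south

I kept the ledger for west, the closed flask, and stopped there. J is the limiting reagent for G, and E covers it: J and D together need 40.0 mM, less than the 60.0 mM of E charged.

1. I took the binding at equilibrium throughout. The smaller root of its quadratic put 4.69 µM into L.X in west.

2. I kept the free catalyst 15.3 µM, the L charged less what X holds at equilibrium. With [L] held there and [E] taken as steady, J decays as a pseudo-first-order species.

3. At the charge in west, J reacted 16.7 times faster than D, so I booked the E spent to G.

4. At the charged [E], the constant was 0.0232 s⁻¹, a half-life of 29.9 s. Over 50 s, this first pass gave 31.4% of J left and 13.7 mM of E spent.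

5. For the second pass I took the mean [E] as 53.1 mM, which gave 0.0205 s⁻¹. My books of west closed at 35.9% of J left and 64.1% as G.

The forecast named west as best, with 65% for west, where I had 64.1%, 38.7% for south-east, 41% for east and 49.8% for south, reasoning that “the batch gets the full time at high J and E”.

The simulation gave west as best, with 65.1% for west, 38.6% for south-east, 40.9% for east and 49.8% for south.

In west at 50.0 s, the relaxation half-life of the binding, both ways together, was 6.84 s, shorter than the 39 s half-life of J by the step to G at that moment, and free L read 78.4% of the catalyst charged at 25.0 s and 76.7% at 50.0 s, against my 76.6%. The run of 50 s was 1.28 of those late half-lives, and west ended with 34.9% of its J unreacted.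

In the neighbour like west but with 0.080 mM of L, the quadratic put 14.0 µM into L.X, so I reckoned free catalyst at 66.0 µM, or 82.5% of the charge; the same two passes, with mean [E] taken as 50.1 mM, put J left at 1.55%. That flask gave L 82.5%, J 2.61% and G 97.4%.

Its constants are assumed; the run is a simulation.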